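## Retrosynthetic overview
1. Ring D (dihydrofuran, closed last): cut C5'–C8 and O4'–C7. This gives the unprotected (2S)-6,8-diprenyl-5,7,2',4'-tetrahydroxyflavanone and unprotected resveratrol. Forward, it is one intermolecular oxidative [3+2] under chiral phosphate control, mirroring the presumed phenol-coupling biosynthesis.
2. Ring C (closed first): cut O1–C2 to a 2'-hydroxychalcone. Forward, it is a chalcone-isomerase-like asymmetric oxa-Michael closure that sets 2S.
3. Chalcone: cut Cα=Cβ to MOM-protected 3,5-diprenylphloroacetophenone and 2,4-bis(methoxymethoxy)benzaldehyde (Claisen–Schmidt).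
4. Prenyl groups: double C-prenylation of phloroacetophenone at the outset.
5. Ring order: rings A and B are bought, ring C closes in step 5, ring D closes in step 7.

The route is written for the forms of the two organocatalysts that give 9 and 15, and their sense of induction must be confirmed in the first run; both pseudo-enantiomers of the thiourea and both enantiomers of the phosphoric acid are equally available.

Locants: flavanone numbering is used, with ring B primed. C7 and C8 are the olefinic carbons of resveratrol next to the 4-hydroxyphenyl ring and the 3,5-dihydroxyphenyl ring. In ring D, C2 = C7 and C3 = C8.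

## Route

Step 1
Reactants: 1 2,4,6-trihydroxyacetophenone; 2 prenyl bromide (2.05 equiv)
Product: 3 1-[2,4,6-trihydroxy-3,5-bis(3-methylbut-2-en-1-yl)phenyl]ethan-1-one
Conditions: KOH (2.1 equiv), H2O, 0 °C → rt, 4 h
Reagents that add atoms: prenyl bromide (2), CC(C)=CCBr
Why: Base-mediated Friedel–Crafts-type C-alkylation of a phloroglucinol phenolate (biomimetic aromatic prenylation): in water the oxygens of the dianion are solvated, so the soft allylic bromide is taken up at the two free ring carbons C3 and C5, over-alkylated dearomatised material is removed by chromatography, and no stereocentre is formed.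

Step 2
Reactants: 3 diprenylphloroacetophenone; 4 chloromethyl methyl ether (2.3 equiv)
Product: 5 1-[2-hydroxy-4,6-bis(methoxymethoxy)-3,5-bis(3-methylbut-2-en-1-yl)phenyl]ethan-1-one
Conditions: MOMCl, iPr2NEt (3 equiv), CH2Cl2, 0 °C → rt
Reagents that add atoms: chloromethyl methyl ether (4), COCCl
Why: Williamson-type O-alkylation (acetal protection): the hard electrophile reacts only at oxygen, the 4-OH and one of the two symmetry-equivalent ortho OH groups are capped, and the last OH is held in a hydrogen bond to the ketone and stays free for the later ring closure.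

Step 3
Reactants: 6 2,4-dihydroxybenzaldehyde; 4 chloromethyl methyl ether (3 equiv)
Product: 7 2,4-bis(methoxymethoxy)benzaldehyde
Conditions: MOMCl, K2CO3 (4 equiv), acetone, reflux
Reagents that add atoms: chloromethyl methyl ether (4), COCCl
Why: Williamson-type O-alkylation: excess reagent at reflux also caps the chelated 2-OH, which prevents phenolate deactivation of the aldehyde in the aldol step and flavylium formation later.

Step 4
Reactants: 5 bis-MOM diprenyl ketone; 7 bis-MOM aldehyde
Product: 8 (E)-3-[2,4-bis(methoxymethoxy)phenyl]-1-[2-hydroxy-4,6-bis(methoxymethoxy)-3,5-bis(3-methylbut-2-en-1-yl)phenyl]prop-2-en-1-one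
Conditions: KOH (50 % aq), EtOH, rt, 36 h; cold aq citric acid to pH 6
Reagents that add atoms: none
Why: Claisen–Schmidt condensation (aldol addition, then E1cB dehydration) gives the E-enone under thermodynamic control; MOM ethers and prenyl groups are inert to hydroxide, and in strong base the product rests as the open-chain phenolate, so no racemic ring closure occurs before step 5.

Step 5
Reactants: 8 tetra-MOM 2'-hydroxychalcone
Product: 9 (2S)-2-[2,4-bis(methoxymethoxy)phenyl]-5,7-bis(methoxymethoxy)-6,8-bis(3-methylbut-2-en-1-yl)chroman-4-one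
Conditions: N-[3,5-bis(trifluoromethyl)phenyl]thiourea of 9-amino-9-deoxy-epi-quinine or 9-amino-9-deoxy-epi-quinidine (15 mol %; whichever pseudo-enantiomer delivers the 2S flavanone), toluene, −10 °C, 5 d
Reagents that add atoms: none
Why: Cinchona-thiourea-catalysed asymmetric intramolecular oxa-Michael addition, a small-molecule copy of chalcone isomerase: the quinuclidine nitrogen deprotonates the only free phenol while the thiourea binds the enone carbonyl, the phenolate adds to one face of Cβ and sets C2 as S, and the twisted 2',6'-dioxygenated aryl ketone makes closure strongly downhill, so the retro-reaction that would racemise C2 is slow at −10 °C.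

Step 6
Reactants: 9 (2S)-tetra-MOM flavanone
Product: 11 (2S)-2-(2,4-dihydroxyphenyl)-5,7-dihydroxy-6,8-bis(3-methylbut-2-en-1-yl)chroman-4-one, via tetrakis(trimethylsilyl) ether 10 (not isolated)
Conditions: TMSOTf (8 equiv), 2,2'-bipyridyl (12 equiv), MeCN, 0 °C → rt; then H2O, rt
Reagents that add atoms: none
Why: Silyl triflate/bipyridyl acetal exchange followed by silyl ether hydrolysis: each aryl MOM ether becomes the aryl TMS ether of 10, the CH2OMe unit is taken up by bipyridyl and released on hydrolysis, and because no acid stronger than bipyridinium is ever present, the doubly donor-activated benzylic C2–O1 bond (the S centre) and the prenyl/ortho-phenol pairs are left alone.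

Step 7
Reactants: 11 (2S)-flavanone; 12 (E)-resveratrol
Product: 15 (2S)-2-[(2R,3R)-3-(3,5-dihydroxyphenyl)-6-hydroxy-2-(4-hydroxyphenyl)-2,3-dihydro-1-benzofuran-5-yl]-5,7-dihydroxy-6,8-bis(3-methylbut-2-en-1-yl)chroman-4-one (target), via quinone methide cation 13 (not isolated), via para-quinone methide adduct 14 (not isolated)
Conditions: 11 (1.5 equiv, excess recovered), 3,3'-bis(2,4,6-triisopropylphenyl)-1,1'-binaphthyl-2,2'-diyl hydrogen phosphate (15 mol %, using the enantiomer that gives 15), 4 Å MS, CH2Cl2/MeCN 4:1, −30 °C; 12 (1.0 equiv, MeCN) and PhI(OAc)2 (1.05 equiv, CH2Cl2) added from two syringe pumps over 8 h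
Reagents that add atoms: none
Why: Proposed new method: the acid-activated trivalent iodine reagent takes two electrons and one proton from the most oxidisable phenol present, the 4-hydroxystilbene 12 (kept at trace concentration by slow addition so it cannot dimerise), to give cation 13, whose only counter-ion that stays unprotonated beside AcOH is the chiral phosphate; the phosphate bridges the 3-OH of 13 and the 4'-OH of 11 by hydrogen bonds, so C5' of ring B (para to 2'-OH, ortho to 4'-OH, the less hindered doubly activated carbon) attacks one face of C8 and sets C3 of ring D as R in 14; the 4'-OH then adds to C7 anti to the neighbouring aryl group to set C2 as R (this closure is reversible under the mild acid, so the trans ring is also the thermodynamic product), and flavanone C2 is untouched at −30 °C; the closest known reaction types are the FeCl3·6H2O dimerisation of resveratrol to ε-viniferin, the PhI(OAc)2-mediated [3+2] dimerisation of isoeugenol, chiral-phosphoric-acid-catalysed formal [3+2] dihydrobenzofuran syntheses run in tandem with an in situ hypervalent iodine oxidation, and remote 1,6- and 1,8-additions of phenols to para-quinone methides.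

## Compound list
1 | 2,4,6-trihydroxyacetophenone | CC(=O)c1c(O)cc(O)cc1O | starting material
2 | prenyl bromide (1-bromo-3-methylbut-2-ene) | CC(C)=CCBr | starting material
3 | 1-[2,4,6-trihydroxy-3,5-bis(3-methylbut-2-en-1-yl)phenyl]ethan-1-one | CC(=O)c1c(O)c(CC=C(C)C)c(O)c(CC=C(C)C)c1O | intermediate
4 | chloromethyl methyl ether (MOMCl) | COCCl | starting material
5 | 1-[2-hydroxy-4,6-bis(methoxymethoxy)-3,5-bis(3-methylbut-2-en-1-yl)phenyl]ethan-1-one | CC(=O)c1c(O)c(CC=C(C)C)c(OCOC)c(CC=C(C)C)c1OCOC | intermediate
6 | 2,4-dihydroxybenzaldehyde | O=Cc1ccc(O)cc1O | starting material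
7 | 2,4-bis(methoxymethoxy)benzaldehyde | O=Cc1ccc(OCOC)cc1OCOC | intermediate
8 | (E)-tetra-MOM 2'-hydroxy-3',5'-diprenylchalcone | COCOc1ccc(/C=C/C(=O)c2c(O)c(CC=C(C)C)c(OCOC)c(CC=C(C)C)c2OCOC)c(OCOC)c1 | intermediate
9 | (2S)-5,7,2',4'-tetrakis(methoxymethoxy)-6,8-diprenylflavanone | CC(C)=CCc1c(OCOC)c(CC=C(C)C)c2c(c1OCOC)C(=O)C[C@@H](c1ccc(OCOC)cc1OCOC)O2 | intermediate
10 | (2S)-5,7,2',4'-tetrakis(trimethylsilyloxy)-6,8-diprenylflavanone | CC(C)=CCc1c(O[Si](C)(C)C)c(CC=C(C)C)c2c(c1O[Si](C)(C)C)C(=O)C[C@@H](c1ccc(O[Si](C)(C)C)cc1O[Si](C)(C)C)O2 | intermediate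
11 | (2S)-5,7,2',4'-tetrahydroxy-6,8-diprenylflavanone | CC(C)=CCc1c(O)c(CC=C(C)C)c2c(c1O)C(=O)C[C@@H](c1ccc(O)cc1O)O2 | intermediate
12 | (E)-resveratrol | Oc1ccc(/C=C/c2cc(O)cc(O)c2)cc1 | starting material
13 | resveratrol-derived quinone methide cation (charge at C8, paired with the chiral phosphate) | O=C1C=CC(=C[CH+]c2cc(O)cc(O)c2)C=C1 | intermediate
14 | (2S)-flavanone bearing at C5' the (R)-1-(3,5-dihydroxyphenyl)-2-(4-oxocyclohexa-2,5-dien-1-ylidene)ethyl group | CC(C)=CCc1c(O)c(CC=C(C)C)c2c(c1O)C(=O)C[C@@H](c1cc([C@H](C=C3C=CC(=O)C=C3)c3cc(O)cc(O)c3)c(O)cc1O)O2 | intermediate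
15 | CNP0230984.1, (2S)-flavanone with (2R,3R)-trans ring D | CC(C)=CCc1c(O)c(CC=C(C)C)c2c(c1O)C(=O)C[C@@H](c1cc3c(cc1O)O[C@@H](c1ccc(O)cc1)[C@@H]3c1cc(O)cc(O)c1)O2 | target

## Count and risks
Total steps: 7. Longest linear sequence: 6 (steps 1, 2, 4, 5, 6, 7).

**Step 7 (highest risk).**
- What can go wrong: resveratrol may homocouple to viniferin-type dimers, ring A or the prenyl groups may be oxidised, the product may couple again, and facial control may be modest.
- Expected outcome: a realistic yield is 15–30 %, with 11 recovered.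
- Why the product is still a single enantiomer: 11 is already enantioenriched, so the wrong-face trans product is a diastereomer. It is removed by reversed-phase HPLC, which also raises the enantiopurity of 15.
- Fallback: build ring D first on a cheap, robust ring B surrogate and close ring C last. It sets out from 6 and 12, uses 5 on the way, and returns to the route at 15.
- Fallback sequence: 12 is added slowly to a tenfold excess of 6 and FeCl3·6H2O in acetone. This is a one-electron, ε-viniferin-type coupling in which nothing but 12 is oxidisable, and 6 is recovered. It gives the racemic trans dihydrobenzofuran aldehyde F1. Preparative chiral SFC gives the (2R,3R)-aldehyde F2 and the discarded (2S,3S)-aldehyde F3. MOMCl/NaH in DMF gives the tetrakis(methoxymethyl) ether F4. Claisen–Schmidt condensation with 5 gives the hexa-MOM chalcone F5. The thiourea-catalysed oxa-Michael closure of step 5, with the pseudo-enantiomer chosen for the 2S flavanone, gives the hexa-MOM flavanone F6, whose C2 epimer is now a separable diastereomer. The TMSOTf/2,2'-bipyridyl protocol of step 6 then leads through the hexakis(trimethylsilyl) ether F7 to 15.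

**Step 5.**
- What can go wrong: unactivated 2'-hydroxychalcones often give only moderate enantiomeric excess, and the reaction is slow.
- Fallback: replace catalysis by resolution with recycling. It sets out from 8 and returns at 9.
- Fallback sequence: NaOAc in refluxing EtOH gives the racemic tetra-MOM flavanone F8. Preparative SFC on a chiral phase delivers 9. The (2R)-tetra-MOM flavanone F9 is returned to the NaOAc equilibration, where it racemises through 8, and is resolved again.

**Step 6.**
- What can go wrong: four acetals must be cleaved without racemising the acid-labile C2 or cyclising the prenyl phenols.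
- Fallback: reset the stereocentre only after all acid chemistry is done. It sets out from 9 and returns at 11.
- Fallback sequence: classical 3 M HCl in refluxing MeOH, with erosion at C2 accepted, gives the racemised tetrahydroxyflavanone F10. Cold aqueous KOH under argon opens ring C. Quick acidification with citric acid at 0 °C precipitates the free pentahydroxychalcone F11. The cinchona thiourea (the pseudo-enantiomer that leads to the 2S series) in toluene/EtOAc at −20 °C then closes F11 to 11; the two ortho OH groups are equivalent, so there is only one regiochemical outcome.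

## Further compounds
F1 | step 7 | racemic trans-3-(3,5-dihydroxyphenyl)-6-hydroxy-2-(4-hydroxyphenyl)-2,3-dihydro-1-benzofuran-5-carbaldehyde | O=Cc1cc2c(cc1O)OC(c1ccc(O)cc1)C2c1cc(O)cc(O)c1
F2 | step 7 | (2R,3R)-3-(3,5-dihydroxyphenyl)-6-hydroxy-2-(4-hydroxyphenyl)-2,3-dihydro-1-benzofuran-5-carbaldehyde | O=Cc1cc2c(cc1O)O[C@@H](c1ccc(O)cc1)[C@@H]2c1cc(O)cc(O)c1
F3 | step 7 | (2S,3S)-3-(3,5-dihydroxyphenyl)-6-hydroxy-2-(4-hydroxyphenyl)-2,3-dihydro-1-benzofuran-5-carbaldehyde | O=Cc1cc2c(cc1O)O[C@H](c1ccc(O)cc1)[C@H]2c1cc(O)cc(O)c1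
F4 | step 7 | (2R,3R)-tetrakis(methoxymethyl) ether of F2 | O=Cc1cc2c(cc1OCOC)O[C@@H](c1ccc(OCOC)cc1)[C@@H]2c1cc(OCOC)cc(OCOC)c1
F5 | step 7 | (E)-hexa-MOM 2'-hydroxychalcone carrying the (2R,3R) ring D | CC(C)=CCc1c(OCOC)c(CC=C(C)C)c(O)c(C(=O)/C=C/c2cc3c(cc2OCOC)O[C@@H](c2ccc(OCOC)cc2)[C@@H]3c2cc(OCOC)cc(OCOC)c2)c1OCOC
F6 | step 7 | hexakis(methoxymethyl) ether of 15 | CC(C)=CCc1c(OCOC)c(CC=C(C)C)c2c(c1OCOC)C(=O)C[C@@H](c1cc3c(cc1OCOC)O[C@@H](c1ccc(OCOC)cc1)[C@@H]3c1cc(OCOC)cc(OCOC)c1)O2
F7 | step 7 | hexakis(trimethylsilyl) ether of 15 | CC(C)=CCc1c(O[Si](C)(C)C)c(CC=C(C)C)c2c(c1O[Si](C)(C)C)C(=O)C[C@@H](c1cc3c(cc1O[Si](C)(C)C)O[C@@H](c1ccc(O[Si](C)(C)C)cc1)[C@@H]3c1cc(O[Si](C)(C)C)cc(O[Si](C)(C)C)c1)O2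
F8 | step 5 | racemic 5,7,2',4'-tetrakis(methoxymethoxy)-6,8-diprenylflavanone | CC(C)=CCc1c(OCOC)c(CC=C(C)C)c2c(c1OCOC)C(=O)CC(c1ccc(OCOC)cc1OCOC)O2
F9 | step 5 | (2R)-5,7,2',4'-tetrakis(methoxymethoxy)-6,8-diprenylflavanone | CC(C)=CCc1c(OCOC)c(CC=C(C)C)c2c(c1OCOC)C(=O)C[C@H](c1ccc(OCOC)cc1OCOC)O2
F10 | step 6 | racemised 5,7,2',4'-tetrahydroxy-6,8-diprenylflavanone | CC(C)=CCc1c(O)c(CC=C(C)C)c2c(c1O)C(=O)CC(c1ccc(O)cc1O)O2
F11 | step 6 | (E)-2',4',6',2,4-pentahydroxy-3',5'-diprenylchalcone | CC(C)=CCc1c(O)c(CC=C(C)C)c(O)c(C(=O)/C=C/c2ccc(O)cc2O)c1O
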